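**Plan**

- Retrosynthesis: the dienone ring is cut at the C(=O)–C(OMe) bond and at the C(spiro)–C(OMe) bond, giving a (2‑methoxyethylidene)cyclohexane C3 unit and methyl 3,3‑dimethoxyacrylate.
- Enabling feature: in the 2,5‑dimethoxycyclohexa‑2,5‑dienone ring the spiro carbon is γ to the carbonyl through CH=C(OMe), and the other OMe‑bearing carbon is the β‑carbon of a vinylogous ester. C(spiro)–CH=C(OMe) therefore acts as an allyl 1,3‑dinucleophile and O=C–CH=C(OMe) as a 1,3‑dielectrophile.
- Forward order: organocatalytic [3+3] annulation gives the cyclohexenone; arylation, carbonyl transposition, hydrogenation and a second arylation give the pentasubstituted cyclohexanone; a C2 stannane is appended; the dienone ring is closed last.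
- Stereochemistry: the organocatalyst sets the ring methyl centre; the first aryl enters anti to it; hydrogenation anti to that aryl sets the ethyl and axial methyl centres; the second aryl enters anti to the first methyl.
- The spiro centre is set in the key step by equatorial C–C bond formation anti to the axial methyl group.

Key step: step 11

Remark: tert‑butyl 3‑oxohexanoate and the (R)‑diarylprolinol silyl ether are taken as catalogue compounds; the carbinol centres of 9 and 14, the tin‑bearing centre of 17 and the alkene geometry of 15 and 17 are left open because all are destroyed later.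

**Step 1**
Reactants: 1 tert‑butyl 3‑oxohexanoate; 2 (E)‑but‑2‑enal
Product: 5 (S)‑2‑ethyl‑5‑methylcyclohex‑2‑en‑1‑one, via Michael adduct 3 (not isolated), via cyclic keto ester 4 (not isolated)
Conditions: (R)‑2‑{bis[3,5‑bis(trifluoromethyl)phenyl](trimethylsilyloxy)methyl}pyrrolidine (10 mol %), PhCO2H (10 mol %), toluene, 23 °C; then p‑TsOH·H2O (20 mol %), 80 °C
Reagents that add atoms: none
Why: Iminium‑activated Michael addition of the β‑keto ester to the enal, then acid‑mediated aldol condensation, tert‑butyl ester cleavage and decarboxylation (organocatalytic cyclohexenone annulation); the (R)‑catalyst shields one face of the (E)‑iminium ion so that C‑5 should form with S configuration.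

**Step 2**
Reactants: 5 (S)‑2‑ethyl‑5‑methylcyclohex‑2‑en‑1‑one; 6 1‑bromo‑2,4,5‑trimethoxybenzene
Product: 8 (5S,6S)‑2‑ethyl‑5‑methyl‑6‑(2,4,5‑trimethoxyphenyl)cyclohex‑2‑en‑1‑one, via silyl dienol ether 7 (not isolated)
Conditions: LDA, TMSCl, THF, −78 °C; then 6, Pd2(dba)3 (cat.), P(t‑Bu)3 (cat.), Bu3SnF, CsF, toluene, 85 °C
Reagents that add atoms: none
Why: Kinetic α'‑deprotonation and silylation give the cross‑conjugated silyl dienol ether, and its fluoride‑promoted palladium‑catalysed α‑arylation is regiospecific for C‑6; the aryl group should enter anti to the neighbouring methyl group, which is also the more stable trans arrangement at this epimerisable centre.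

**Step 3**
Reactants: 8 (5S,6S)‑2‑ethyl‑5‑methyl‑6‑(2,4,5‑trimethoxyphenyl)cyclohex‑2‑en‑1‑one
Product: 9 (5S,6S)‑2‑ethyl‑1,5‑dimethyl‑6‑(2,4,5‑trimethoxyphenyl)cyclohex‑2‑en‑1‑ol (C‑1 epimers)
Conditions: MeLi, CeCl3, THF, −78 °C
Reagents that add atoms: methyllithium, [Li]C
Why: Organocerium (Imamoto) 1,2‑addition to an enolisable enone carbonyl; the new carbinol centre is destroyed in step 4.

**Step 4**
Reactants: 9 (5S,6S)‑2‑ethyl‑1,5‑dimethyl‑6‑(2,4,5‑trimethoxyphenyl)cyclohex‑2‑en‑1‑ol
Product: 10 (4R,5S)‑2‑ethyl‑3,5‑dimethyl‑4‑(2,4,5‑trimethoxyphenyl)cyclohex‑2‑en‑1‑one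
Conditions: pyridinium chlorochromate (C5H5NH[CrO3Cl]), 4 Å molecular sieves, CH2Cl2, 23 °C
Reagents that add atoms: pyridinium chlorochromate, [O-][Cr](=O)(=O)Cl.c1cc[nH+]cc1
Why: Dauben oxidative 1,3‑transposition: [3,3] shift of the tertiary allylic chromate ester and oxidation of the secondary allylic chromate give the β‑methyl enone, leaving both stereocentres untouched.

**Step 5**
Reactants: 10 (4R,5S)‑2‑ethyl‑3,5‑dimethyl‑4‑(2,4,5‑trimethoxyphenyl)cyclohex‑2‑en‑1‑one
Product: 11 (2R,3R,4R,5S)‑2‑ethyl‑3,5‑dimethyl‑4‑(2,4,5‑trimethoxyphenyl)cyclohexan‑1‑one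
Conditions: H2 (1 atm), Pd/C, EtOAc, 23 °C
Reagents that add atoms: none
Why: Heterogeneous catalytic hydrogenation should add both hydrogens syn to the alkene face opposite the 4‑aryl group (pseudoaxial through allylic strain with the 3‑methyl group), setting C‑2 and C‑3 cis to the aryl group.

**Step 6**
Reactants: 11 (2R,3R,4R,5S)‑2‑ethyl‑3,5‑dimethyl‑4‑(2,4,5‑trimethoxyphenyl)cyclohexan‑1‑one; 6 1‑bromo‑2,4,5‑trimethoxybenzene
Product: 13 (2R,3R,4S,5R,6R)‑2‑ethyl‑3,5‑dimethyl‑4,6‑bis(2,4,5‑trimethoxyphenyl)cyclohexan‑1‑one, via silyl enol ether 12 (not isolated)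
Conditions: LDA, TMSCl, THF, −78 °C; then 6, Pd2(dba)3 (cat.), P(t‑Bu)3 (cat.), Bu3SnF, CsF, toluene, 85 °C
Reagents that add atoms: none
Why: Kinetic deprotonation at the methylene α‑carbon, silylation and the same palladium‑catalysed silyl enol ether arylation as in step 2, under non‑equilibrating conditions that protect C‑2; the aryl group should be delivered anti to the 5‑methyl group into the equatorial position.

**Step 7**
Reactants: 13 (2R,3R,4S,5R,6R)‑2‑ethyl‑3,5‑dimethyl‑4,6‑bis(2,4,5‑trimethoxyphenyl)cyclohexan‑1‑one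
Product: 14 1‑vinylcyclohexan‑1‑ol derived from 13 (ring stereocentres as in 13, C‑1 epimers)
Conditions: CH2=CHMgBr, CeCl3, THF, −78 to 0 °C
Reagents that add atoms: vinylmagnesium bromide, C=C[Mg]Br
Why: Organocerium 1,2‑addition of a vinyl nucleophile to a hindered, enolisable α‑aryl ketone; the new carbinol carbon becomes sp2 in step 8.

**Step 8**
Reactants: 14 1‑vinylcyclohexan‑1‑ol derived from 13
Product: 15 2‑(cyclohexylidene)acetaldehyde derived from 13 (ring stereocentres unchanged)
Conditions: pyridinium chlorochromate (C5H5NH[CrO3Cl]), 4 Å molecular sieves, CH2Cl2, 23 °C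
Reagents that add atoms: pyridinium chlorochromate, [O-][Cr](=O)(=O)Cl.c1cc[nH+]cc1
Why: Babler–Dauben oxidative transposition of a tertiary vinyl carbinol ([3,3] chromate shift, then oxidation) gives the enal without a free carbocation next to the electron‑rich arene.

**Step 9**
Reactants: 15 2‑(cyclohexylidene)acetaldehyde derived from 13
Product: 17 tributyl[2‑(cyclohexylidene)‑1‑methoxyethyl]stannane derived from 13, via lithium stannyl alkoxide 16 (not isolated)
Conditions: Bu3SnLi, THF, −78 °C; then MeI, DMPU, −78 to 0 °C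
Reagents that add atoms: tributylstannyllithium, [Li][Sn](CCCC)(CCCC)CCCC; iodomethane, CI
Why: 1,2‑Addition of the stannyl anion to the aldehyde and O‑methylation of the alkoxide (Still‑type α‑alkoxystannane synthesis); the tin‑bearing centre is lost in step 11.

**Step 10**
Reactants: 18 methyl cyanoacetate
Product: 21 methyl 3,3‑dimethoxyprop‑2‑enoate, via imidate hydrochloride 19 (not isolated), via orthoester 20 (not isolated)
Conditions: HCl (g), MeOH (1 equiv), Et2O, 0 °C; then MeOH, 23 °C; then distillation from cat. p‑TsOH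
Reagents that add atoms: methanol, CO
Why: Pinner reaction of the nitrile, methanolysis of the imidate salt to the orthoester and acid‑catalysed loss of methanol give the ketene acetal ester.

**Step 11**
Reactants: 17 tributyl[2‑(cyclohexylidene)‑1‑methoxyethyl]stannane derived from 13; 21 methyl 3,3‑dimethoxyprop‑2‑enoate
Product: 25 tatanan B, via allyllithium 22 (not isolated), via dienyl ketone 23 (not isolated), via lithium trienolate 24 (not isolated)
Conditions: n‑BuLi, THF, −78 °C; cannulate into 21 (3 equiv), THF, −78 °C; then LiHMDS, −78 to 23 °C; aq NH4Cl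
Reagents that add atoms: none
Why: Proposed new method: tin–lithium exchange gives the α‑methoxyallyllithium 22, which is acylated at its oxygen‑bearing carbon by the ester carbonyl of 21 (first bond); LiHMDS then converts ketone 23 into the chelated cross‑conjugated trienolate 24, which closes by a thermal disrotatory 6π electrocyclisation (formally a 6‑endo‑trig attack of the γ‑carbon on the ketene acetal carbon, second bond) and expels methoxide to give the vinylogous ester directly. The closest known reaction types are the Claisen‑type acylation of heteroatom‑stabilised allyl anions and the [3+3] annulation of allyl anions with α‑oxo ketene dithioacetals, which uses the same 1,3‑dinucleophile/1,3‑dielectrophile pairing. The only new stereocentre is the spiro carbon, the exocyclic sp2 carbon of 24: the ketene acetal carbon should bond from the equatorial direction because the axial face is blocked by the 1,3‑related axial methyl group, placing the C(OMe)= arm equatorial and the CH= arm axial as in tatanan B. Site selectivity in the acylation is expected because the γ‑carbon of 22 is fully substituted and flanked by two substituted ring carbons, and because a hard organolithium should add to the ester carbonyl and not to the β‑carbon deactivated by two methoxy groups. Inverse addition into excess 21 limits quenching of 22 by the acidic ketone 23; both alkene isomers converge on 24, and O‑ or α‑C‑closure would give four‑membered rings.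

**Compound list**

1 | tert‑butyl 3‑oxohexanoate | CCCC(=O)CC(=O)OC(C)(C)C | starting material
2 | (E)‑but‑2‑enal | C/C=C/C=O | starting material
3 | tert‑butyl (3S)‑2‑butanoyl‑3‑methyl‑5‑oxopentanoate (C‑2 epimers) | CCCC(=O)C([C@@H](C)CC=O)C(=O)OC(C)(C)C | intermediate
4 | tert‑butyl (6S)‑3‑ethyl‑6‑methyl‑2‑oxocyclohex‑3‑ene‑1‑carboxylate (C‑1 epimers) | CCC1=CC[C@H](C)C(C(=O)OC(C)(C)C)C1=O | intermediate
5 | (S)‑2‑ethyl‑5‑methylcyclohex‑2‑en‑1‑one | CCC1=CC[C@H](C)CC1=O | intermediate
6 | 1‑bromo‑2,4,5‑trimethoxybenzene | COc1cc(OC)c(OC)cc1Br | starting material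
7 | (S)‑[(6‑ethyl‑3‑methylcyclohexa‑1,5‑dien‑1‑yl)oxy]trimethylsilane | CCC1=CC[C@H](C)C=C1O[Si](C)(C)C | intermediate
8 | (5S,6S)‑2‑ethyl‑5‑methyl‑6‑(2,4,5‑trimethoxyphenyl)cyclohex‑2‑en‑1‑one | O=C1[C@H](c2cc(OC)c(OC)cc2OC)[C@@H](C)CC=C1CC | intermediate
9 | (5S,6S)‑2‑ethyl‑1,5‑dimethyl‑6‑(2,4,5‑trimethoxyphenyl)cyclohex‑2‑en‑1‑ol (C‑1 epimers) | CC1(O)[C@H](c2cc(OC)c(OC)cc2OC)[C@@H](C)CC=C1CC | intermediate
10 | (4R,5S)‑2‑ethyl‑3,5‑dimethyl‑4‑(2,4,5‑trimethoxyphenyl)cyclohex‑2‑en‑1‑one | CCC1=C(C)[C@H](c2cc(OC)c(OC)cc2OC)[C@@H](C)CC1=O | intermediate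
11 | (2R,3R,4R,5S)‑2‑ethyl‑3,5‑dimethyl‑4‑(2,4,5‑trimethoxyphenyl)cyclohexan‑1‑one | CC[C@@H]1[C@H](C)[C@H](c2cc(OC)c(OC)cc2OC)[C@@H](C)CC1=O | intermediate
12 | trimethylsilyl enol ether of 11 (C‑1=C‑6) | CC[C@@H]1[C@H](C)[C@H](c2cc(OC)c(OC)cc2OC)[C@@H](C)C=C1O[Si](C)(C)C | intermediate
13 | (2R,3R,4S,5R,6R)‑2‑ethyl‑3,5‑dimethyl‑4,6‑bis(2,4,5‑trimethoxyphenyl)cyclohexan‑1‑one | CC[C@@H]1[C@H](C)[C@H](c2cc(OC)c(OC)cc2OC)[C@@H](C)[C@H](c2cc(OC)c(OC)cc2OC)C1=O | intermediate
14 | 1‑vinylcyclohexan‑1‑ol from 13 (C‑1 epimers) | CC[C@@H]1[C@H](C)[C@H](c2cc(OC)c(OC)cc2OC)[C@@H](C)[C@H](c2cc(OC)c(OC)cc2OC)C1(O)C=C | intermediate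
15 | 2‑(cyclohexylidene)acetaldehyde from 13 (alkene isomers) | CC[C@@H]1[C@H](C)[C@H](c2cc(OC)c(OC)cc2OC)[C@@H](C)[C@H](c2cc(OC)c(OC)cc2OC)C1=CC=O | intermediate
16 | lithium 2‑(cyclohexylidene)‑1‑(tributylstannyl)ethoxide from 15 | CC[C@@H]1[C@H](C)[C@H](c2cc(OC)c(OC)cc2OC)[C@@H](C)[C@H](c2cc(OC)c(OC)cc2OC)C1=CC(O[Li])[Sn](CCCC)(CCCC)CCCC | intermediate
17 | tributyl[2‑(cyclohexylidene)‑1‑methoxyethyl]stannane from 15 | CC[C@@H]1[C@H](C)[C@H](c2cc(OC)c(OC)cc2OC)[C@@H](C)[C@H](c2cc(OC)c(OC)cc2OC)C1=CC(OC)[Sn](CCCC)(CCCC)CCCC | intermediate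
18 | methyl cyanoacetate | COC(=O)CC#N | starting material
19 | methyl 3‑imino‑3‑methoxypropanoate hydrochloride | COC(=O)CC(=[NH2+])OC.[Cl-] | intermediate
20 | methyl 3,3,3‑trimethoxypropanoate | COC(=O)CC(OC)(OC)OC | intermediate
21 | methyl 3,3‑dimethoxyprop‑2‑enoate | COC(=O)C=C(OC)OC | intermediate
22 | [2‑(cyclohexylidene)‑1‑methoxyethyl]lithium from 17 | CC[C@@H]1[C@H](C)[C@H](c2cc(OC)c(OC)cc2OC)[C@@H](C)[C@H](c2cc(OC)c(OC)cc2OC)C1=CC([Li])OC | intermediate
23 | 5‑(cyclohexylidene)‑1,1,4‑trimethoxypent‑1‑en‑3‑one from 22 | CC[C@@H]1[C@H](C)[C@H](c2cc(OC)c(OC)cc2OC)[C@@H](C)[C@H](c2cc(OC)c(OC)cc2OC)C1=CC(OC)C(=O)C=C(OC)OC | intermediate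
24 | lithium trienolate of 23 | CC[C@@H]1[C@H](C)[C@H](c2cc(OC)c(OC)cc2OC)[C@@H](C)[C@H](c2cc(OC)c(OC)cc2OC)C1=CC(OC)=C(O[Li])C=C(OC)OC | intermediate
25 | tatanan B | CC[C@@H]1[C@H](C)[C@H](c2cc(OC)c(OC)cc2OC)[C@@H](C)[C@H](c2cc(OC)c(OC)cc2OC)[C@]12C=C(OC)C(=O)C=C2OC | target

**Step count and risks**

Total steps: 11. Longest linear sequence: 10 (steps 1–9 and 11; step 10 is a one‑step side branch).

Steps most likely to fail:

1. Step 11 (proposed new method). The allyllithium may be acylated at the wrong terminus or attack the ketene acetal carbon of the acrylate, it may be protonated by the ketone as it forms, or the crowded ring closure may stall at the open‑chain ketone. The fallback uses known reaction types, sets out from 13 and returns at 25. Methoxymethylenation of 13 with Ph3P=CHOMe gives the methyl enol ether F1, and aqueous acid gives the cyclohexanecarbaldehyde F2. Its potassium enolate (KOt‑Bu, THF) is alkenylated by addition–elimination on 1,4,4‑trimethoxybut‑3‑en‑2‑one F3 (made from methoxyacetyl chloride, 1,1‑dimethoxyethene and Et3N). Attack should again be equatorial, anti to the axial methyl group, giving the keto aldehyde F4. Intramolecular aldol condensation (K2CO3, MeOH) then closes the dienone ring to 25.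

2. Step 5. Facial selectivity of the hydrogenation may be poor, because the 5‑methyl group sits on the face from which hydrogen must add while the aryl group blocks the other. The fallback sets out from 10 and returns at 11. Luche reduction (NaBH4, CeCl3, MeOH) should deliver hydride anti to the 5‑methyl group and give the allylic alcohol F5 with hydroxyl cis to that methyl group. Hydroxyl‑directed hydrogenation with [Ir(cod)(PCy3)(py)]PF6 and H2 then adds hydrogen from the hydroxyl face to give the cyclohexanol F6, and Dess–Martin oxidation gives 11.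

3. Step 2. Oxidative addition and transmetalation may be slow with the hindered, electron‑rich bromide, and the enolate may equilibrate to the extended dienolate and lose regiochemistry. The fallback reverses the polarity, sets out from 5 and returns at 8. The silyl dienol ether 7, made as in step 2, is brominated with NBS to the α'‑bromo enone F7. Nickel‑catalysed Negishi coupling (NiCl2·glyme, bis(oxazoline) ligand) with (2,4,5‑trimethoxyphenyl)zinc chloride F8 (from 6, n‑BuLi, then ZnCl2) gives 8 after equilibration to the trans isomer.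

**Further compounds**

F1 | step 11 | (methoxymethylidene)cyclohexane from 13 | CC[C@@H]1[C@H](C)[C@H](c2cc(OC)c(OC)cc2OC)[C@@H](C)[C@H](c2cc(OC)c(OC)cc2OC)C1=COC
F2 | step 11 | cyclohexanecarbaldehyde from 13 (C‑1 epimers) | CC[C@@H]1[C@H](C)[C@H](c2cc(OC)c(OC)cc2OC)[C@@H](C)[C@H](c2cc(OC)c(OC)cc2OC)C1C=O
F3 | step 11 | 1,4,4‑trimethoxybut‑3‑en‑2‑one | COCC(=O)C=C(OC)OC
F4 | step 11 | 1‑(1,4‑dimethoxy‑3‑oxobut‑1‑enyl)cyclohexanecarbaldehyde from F2 | CC[C@@H]1[C@H](C)[C@H](c2cc(OC)c(OC)cc2OC)[C@@H](C)[C@H](c2cc(OC)c(OC)cc2OC)[C@@]1(C=O)C(OC)=CC(=O)COC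
F5 | step 5 | allylic alcohol from 10 (hydroxyl cis to the 5‑methyl group) | CCC1=C(C)[C@H](c2cc(OC)c(OC)cc2OC)[C@@H](C)C[C@H]1O
F6 | step 5 | cyclohexanol from F5 | CC[C@@H]1[C@H](C)[C@H](c2cc(OC)c(OC)cc2OC)[C@@H](C)C[C@H]1O
F7 | step 2 | (5S)‑6‑bromo‑2‑ethyl‑5‑methylcyclohex‑2‑en‑1‑one (C‑6 epimers) | CCC1=CC[C@H](C)C(Br)C1=O
F8 | step 2 | (2,4,5‑trimethoxyphenyl)zinc chloride | COc1cc(OC)c(OC)cc1[Zn]Cl
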